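Ring A (O1, C2, C3, C4, C5) is disconnected across the C5=C6 ylidene to a C6 aldehyde, so the only stereocentre, C7, becomes the α-carbon of that aldehyde. Its precursor, an all-(E) enal, carries C6–C17 with the three methyl branches from farnesol (C12 to C1), while C18 and furan ring B come from furan-3-ylmethanol. Because C7=C8 is the only alkene conjugated to the C6 carbonyl, an ene-reductase delivers hydride to C8 and a proton to C7 in one operation, setting (7S) and leaving C11=C12, C15=C16 and ring B untouched. Bromo-olefination, aldol addition and copper-catalysed lactonisation then build ring A with the (E)-ylidene.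

Key step: step 11

Assumption: the target is made exactly as drawn, with C7 (S) and the C5=C6 ylidene (E), that is, O1 and C7 on opposite sides; (2E,6E)-farnesyl acetate, the acetate of farnesol, is bought as such.

Step 1
Reactants: 1 (2E,6E)-3,7,11-trimethyldodeca-2,6,10-trien-1-yl acetate
Product: 2 (2E,6E,10E)-12-hydroxy-3,7,11-trimethyldodeca-2,6,10-trien-1-yl acetate
Conditions: SeO2 (0.1 equiv), t-BuOOH (70% aq., 3 equiv), salicylic acid (0.1 equiv), CH2Cl2, 0 °C to rt
Reagents that add atoms: tert-butyl hydroperoxide, CC(C)(C)OO; selenium dioxide, O=[Se]=O (relays the oxygen atom)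
Why: Catalytic SeO2 allylic oxidation (Riley type, ene reaction then [2,3]-sigmatropic shift) attacks the terminal, most electron-rich trisubstituted alkene at its (E)-methyl group, the C2=C3 alkene being deactivated by the allylic acetate, and should give the (E)-allylic alcohol.

Step 2
Reactants: 2 (2E,6E,10E)-12-hydroxy-3,7,11-trimethyldodeca-2,6,10-trien-1-yl acetate
Product: 3 (2E,6E,10E)-12-[(tert-butyldimethylsilyl)oxy]-3,7,11-trimethyldodeca-2,6,10-trien-1-yl acetate
Conditions: TBSCl, imidazole, DMF, 0 °C to rt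
Reagents that add atoms: tert-butyldimethylsilyl chloride, CC(C)(C)[Si](C)(C)Cl
Why: Imidazole-promoted silylation of the primary allylic alcohol masks this oxygen for the chlorination and Grignard steps.

Step 3
Reactants: 3 (2E,6E,10E)-12-[(tert-butyldimethylsilyl)oxy]-3,7,11-trimethyldodeca-2,6,10-trien-1-yl acetate
Product: 4 (2E,6E,10E)-12-[(tert-butyldimethylsilyl)oxy]-3,7,11-trimethyldodeca-2,6,10-trien-1-ol
Conditions: K2CO3 (0.2 equiv), MeOH, rt
Reagents that add atoms: none
Why: Base-catalysed transesterification (methanolysis) should remove the acetate and leave the silyl ether alone.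

Step 4
Reactants: 4 (2E,6E,10E)-12-[(tert-butyldimethylsilyl)oxy]-3,7,11-trimethyldodeca-2,6,10-trien-1-ol
Product: 5 tert-butyl{[(2E,6E,10E)-12-chloro-2,6,10-trimethyldodeca-2,6,10-trien-1-yl]oxy}dimethylsilane
Conditions: PPh3, CCl4, MeCN, 0 °C to rt
Reagents that add atoms: tetrachloromethane, ClC(Cl)(Cl)Cl
Why: The Appel reaction replaces the primary allylic hydroxyl by chloride through SN2 displacement of an oxyphosphonium ion, which for geraniol-type alcohols proceeds without allylic transposition or loss of the (E) geometry.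

Step 5
Reactants: 6 furan-3-ylmethanol
Product: 7 3-(chloromethyl)furan
Conditions: SOCl2, pyridine, Et2O, 0 °C
Reagents that add atoms: thionyl chloride, O=S(Cl)Cl
Why: Chlorination of the primary alcohol through its chlorosulfite (Darzens-type, pyridine as acid scavenger) should give the 3-furylmethyl chloride, which is handled cold as a solution.

Step 6
Reactants: 7 3-(chloromethyl)furan; 5 tert-butyl{[(2E,6E,10E)-12-chloro-2,6,10-trimethyldodeca-2,6,10-trien-1-yl]oxy}dimethylsilane
Product: 9 tert-butyl{[(2E,6E,10E)-13-(furan-3-yl)-2,6,10-trimethyltrideca-2,6,10-trien-1-yl]oxy}dimethylsilane, via (furan-3-ylmethyl)magnesium chloride 8 (not isolated)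
Conditions: Mg, THF, rt; then 5, Li2CuCl4 (3 mol %), THF, 0 °C
Reagents that add atoms: none
Why: Copper-catalysed Grignard cross-coupling (Kochi type) of a 3-furylmethyl reagent with a primary allylic chloride should take place at the α-carbon with retention of the (E) alkene, and the silyl ether is inert to it.

Step 7
Reactants: 9 tert-butyl{[(2E,6E,10E)-13-(furan-3-yl)-2,6,10-trimethyltrideca-2,6,10-trien-1-yl]oxy}dimethylsilane
Product: 10 (2E,6E,10E)-13-(furan-3-yl)-2,6,10-trimethyltrideca-2,6,10-trien-1-ol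
Conditions: Bu4NF, THF, 0 °C to rt
Reagents that add atoms: none
Why: Fluoride-induced cleavage of the silyl ether (desilylation) frees the primary allylic alcohol without touching ring B or the alkenes.

Step 8
Reactants: 10 (2E,6E,10E)-13-(furan-3-yl)-2,6,10-trimethyltrideca-2,6,10-trien-1-ol
Product: 11 (2E,6E,10E)-13-(furan-3-yl)-2,6,10-trimethyltrideca-2,6,10-trienal
Conditions: MnO2 (activated, excess), CH2Cl2, rt
Reagents that add atoms: none
Why: MnO2 oxidises allylic alcohols selectively to enals with retention of the (E) geometry and does not attack the furan or the isolated alkenes.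

Step 9
Reactants: 12 methyl 2-[bis(2,2,2-trifluoroethoxy)phosphoryl]acetate
Product: 13 methyl 2-[bis(2,2,2-trifluoroethoxy)phosphoryl]-2,2-dibromoacetate
Conditions: Br2, aq. NaOH (NaOBr), 0 °C, short contact; extraction into CH2Cl2
Reagents that add atoms: bromine, BrBr (delivered as sodium hypobromite, [Na+].[O-]Br)
Why: Hypobromite halogenation of the active methylene (haloform-type α-bromination of a phosphonoacetate) runs to the dibromide because the monobromide is the more acidic, which is why exhaustive bromination and later half-reduction is cleaner than direct monobromination.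

Step 10
Reactants: 13 methyl 2-[bis(2,2,2-trifluoroethoxy)phosphoryl]-2,2-dibromoacetate
Product: 14 methyl 2-[bis(2,2,2-trifluoroethoxy)phosphoryl]-2-bromoacetate (racemic)
Conditions: SnCl2·2H2O, EtOH/H2O, 0 °C
Reagents that add atoms: none
Why: SnCl2 reduces one C–Br bond of the gem-dibromide (reductive monodehalogenation of an α,α-dihalo phosphonoacetate) and should stop at the monobromide.

Step 11
Reactants: 11 (2E,6E,10E)-13-(furan-3-yl)-2,6,10-trimethyltrideca-2,6,10-trienal
Product: 15 (2S,6E,10E)-13-(furan-3-yl)-2,6,10-trimethyltrideca-6,10-dienal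
Conditions: ene-reductase (Old Yellow Enzyme homologue, (S)-selective, picked from a screening panel), NADP+ (cat.), D-glucose, glucose dehydrogenase, KH2PO4/K2HPO4 buffer pH 7.0, MTBE overlay, 30 °C
Reagents that add atoms: none
Why: Reduced flavin, regenerated by NADPH from the glucose/glucose dehydrogenase couple, transfers hydride to C8 of the enal, whose C6 carbonyl is hydrogen-bonded in the active site, and the conserved tyrosine then protonates C7 from the opposite face, a net anti addition of H2. The closest known reaction type is the Old Yellow Enzyme bioreduction of (E)-2-methyl-2-enals such as 2-methylpent-2-enal and α-methylcinnamaldehydes to 2-methyl aldehydes. No ring is formed. C7 is controlled by the enzyme, because the fixed geometry of hydride and proton delivery to the bound (E)-enal decides the face, and an (S)-selective homologue is chosen by screening against its (R)-selective relatives. The step needs chemoselectivity over the C11=C12 and C15=C16 alkenes, ring B and the aldehyde, and this is secured because only an alkene conjugated to the bound carbonyl accepts flavin hydride and because the isolated enzyme brings no alcohol dehydrogenase. Neutral pH, the organic overlay that takes up 15 as it forms and immediate use in step 12 should limit racemisation of the enolisable C7.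

Step 12
Reactants: 15 (2S,6E,10E)-13-(furan-3-yl)-2,6,10-trimethyltrideca-6,10-dienal; 14 methyl 2-[bis(2,2,2-trifluoroethoxy)phosphoryl]-2-bromoacetate
Product: 16 methyl (2E,4S,8E,12E)-2-bromo-15-(furan-3-yl)-4,8,12-trimethylpentadeca-2,8,12-trienoate
Conditions: KOt-Bu, 18-crown-6, THF, −78 °C
Reagents that add atoms: none
Why: Horner–Wadsworth–Emmons olefination with the bis(trifluoroethyl) bromophosphonate (Still–Gennari-type reagent) eliminates fast from the kinetic adduct and should place the C7 chain cis to the ester, that is, give the (2E)-2-bromoacrylate with bromine trans to the chain, while the cold, weakly basic medium should preserve the α-stereocentre of 15, which becomes C4 of 16.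

Step 13
Reactants: 16 methyl (2E,4S,8E,12E)-2-bromo-15-(furan-3-yl)-4,8,12-trimethylpentadeca-2,8,12-trienoate
Product: 17 (2E,4S,8E,12E)-2-bromo-15-(furan-3-yl)-4,8,12-trimethylpentadeca-2,8,12-trien-1-ol
Conditions: i-Bu2AlH (2.2 equiv), CH2Cl2, −78 °C; aq. KNaC4H4O6 (Rochelle salt)
Reagents that add atoms: none
Why: i-Bu2AlH reduces the conjugated ester in a 1,2 sense to the allylic alcohol (hydride reduction) without touching the vinyl bromide or the alkene geometry.

Step 14
Reactants: 17 (2E,4S,8E,12E)-2-bromo-15-(furan-3-yl)-4,8,12-trimethylpentadeca-2,8,12-trien-1-ol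
Product: 18 (2E,4S,8E,12E)-2-bromo-15-(furan-3-yl)-4,8,12-trimethylpentadeca-2,8,12-trienal
Conditions: Dess–Martin periodinane, NaHCO3, CH2Cl2, 0 °C
Reagents that add atoms: none
Why: Dess–Martin oxidation under bicarbonate buffering gives the α-bromo enal under neutral conditions, which guards the (2E) geometry and the γ-stereocentre, and the crude aldehyde is used at once.

Step 15
Reactants: 19 propanoic acid; 18 (2E,4S,8E,12E)-2-bromo-15-(furan-3-yl)-4,8,12-trimethylpentadeca-2,8,12-trienal
Product: 21 (4E,6S,10E,14E)-4-bromo-17-(furan-3-yl)-3-hydroxy-2,6,10,14-tetramethylheptadeca-4,10,14-trienoic acid (mixture of C2/C3 diastereomers), via dilithium prop-1-ene-1,1-bis(olate) 20 (not isolated)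
Conditions: LiN(i-Pr)2 (2.1 equiv per acid), THF, −78 to 0 °C; then 18, −78 °C; aq. HCl to pH 3 at 0 °C
Reagents that add atoms: none
Why: Aldol addition of the dilithium enediolate of propanoic acid to the aldehyde (carboxylic acid dianion aldol) is faster than any deprotonation of the enal and gives the β-hydroxy acid directly, the two new centres being a mixture that converges in step 17.

Step 16
Reactants: 21 (4E,6S,10E,14E)-4-bromo-17-(furan-3-yl)-3-hydroxy-2,6,10,14-tetramethylheptadeca-4,10,14-trienoic acid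
Product: 22 (5E)-5-[(2S,6E,10E)-13-(furan-3-yl)-2,6,10-trimethyltrideca-6,10-dien-1-ylidene]-4-hydroxy-3-methyloxolan-2-one (mixture of C3/C4 diastereomers)
Conditions: CuI (10 mol %), trans-N,N'-dimethylcyclohexane-1,2-diamine (20 mol %), K2CO3 (2 equiv), THF, 65 °C
Reagents that add atoms: none
Why: Copper-catalysed intramolecular O-vinylation of the carboxylate by the vinyl bromide (Ullmann-type C–O coupling, 5-exo closure of ring A) is stereospecific with retention, so the bromine trans to C7 is replaced by O1 trans to C7, the (E)-ylidene, and the sp3 carbons C3 and C4 let the acid reach C5 whatever their configuration.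

Step 17
Reactants: 22 (5E)-5-[(2S,6E,10E)-13-(furan-3-yl)-2,6,10-trimethyltrideca-6,10-dien-1-ylidene]-4-hydroxy-3-methyloxolan-2-one
Product: 23 (5E)-5-[(2S,6E,10E)-13-(furan-3-yl)-2,6,10-trimethyltrideca-6,10-dien-1-ylidene]-4-hydroxy-3-methylfuran-2(5H)-one
Conditions: Dess–Martin periodinane, NaHCO3, CH2Cl2, 0 °C
Reagents that add atoms: none
Why: Dess–Martin oxidation of the secondary allylic alcohol at C4 gives the 2,4-dione, which enolises to the tetronic acid and erases the C3 and C4 stereocentres, while the C5=C6 geometry and C7 are not involved.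

Step 18
Reactants: 23 (5E)-5-[(2S,6E,10E)-13-(furan-3-yl)-2,6,10-trimethyltrideca-6,10-dien-1-ylidene]-4-hydroxy-3-methylfuran-2(5H)-one; 24 hexadecanoyl chloride
Product: 25 (2E)-2-[(2S,6E,10E)-13-(furan-3-yl)-2,6,10-trimethyltrideca-6,10-dien-1-ylidene]-4-methyl-5-oxo-2,5-dihydrofuran-3-yl hexadecanoate
Conditions: i-Pr2NEt, CH2Cl2, −20 to 0 °C
Reagents that add atoms: none
Why: O-acylation of the tetronate anion with the acid chloride (esterification of a vinylogous acid) occurs at O4 because C3 is blocked by its methyl group, and the hindered, non-nucleophilic base at low temperature avoids conjugate addition to C6 that could isomerise the ylidene.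

Compound list
1 | (2E,6E)-3,7,11-trimethyldodeca-2,6,10-trien-1-yl acetate ((2E,6E)-farnesyl acetate) | CC(C)=CCC/C(C)=C/CC/C(C)=C/COC(C)=O | starting material
2 | (2E,6E,10E)-12-hydroxy-3,7,11-trimethyldodeca-2,6,10-trien-1-yl acetate | OC/C(C)=C/CC/C(C)=C/CC/C(C)=C/COC(C)=O | intermediate
3 | (2E,6E,10E)-12-[(tert-butyldimethylsilyl)oxy]-3,7,11-trimethyldodeca-2,6,10-trien-1-yl acetate | CC(C)(C)[Si](C)(C)OC/C(C)=C/CC/C(C)=C/CC/C(C)=C/COC(C)=O | intermediate
4 | (2E,6E,10E)-12-[(tert-butyldimethylsilyl)oxy]-3,7,11-trimethyldodeca-2,6,10-trien-1-ol | CC(C)(C)[Si](C)(C)OC/C(C)=C/CC/C(C)=C/CC/C(C)=C/CO | intermediate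
5 | tert-butyl{[(2E,6E,10E)-12-chloro-2,6,10-trimethyldodeca-2,6,10-trien-1-yl]oxy}dimethylsilane | CC(C)(C)[Si](C)(C)OC/C(C)=C/CC/C(C)=C/CC/C(C)=C/CCl | intermediate
6 | furan-3-ylmethanol | OCc1ccoc1 | starting material
7 | 3-(chloromethyl)furan | ClCc1ccoc1 | intermediate
8 | (furan-3-ylmethyl)magnesium chloride | Cl[Mg]Cc1ccoc1 | intermediate (not isolated)
9 | tert-butyl{[(2E,6E,10E)-13-(furan-3-yl)-2,6,10-trimethyltrideca-2,6,10-trien-1-yl]oxy}dimethylsilane | CC(C)(C)[Si](C)(C)OC/C(C)=C/CC/C(C)=C/CC/C(C)=C/CCc1ccoc1 | intermediate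
10 | (2E,6E,10E)-13-(furan-3-yl)-2,6,10-trimethyltrideca-2,6,10-trien-1-ol | OC/C(C)=C/CC/C(C)=C/CC/C(C)=C/CCc1ccoc1 | intermediate
11 | (2E,6E,10E)-13-(furan-3-yl)-2,6,10-trimethyltrideca-2,6,10-trienal | O=C/C(C)=C/CC/C(C)=C/CC/C(C)=C/CCc1ccoc1 | intermediate (precursor of the key step)
12 | methyl 2-[bis(2,2,2-trifluoroethoxy)phosphoryl]acetate | COC(=O)CP(=O)(OCC(F)(F)F)OCC(F)(F)F | starting material
13 | methyl 2-[bis(2,2,2-trifluoroethoxy)phosphoryl]-2,2-dibromoacetate | COC(=O)C(Br)(Br)P(=O)(OCC(F)(F)F)OCC(F)(F)F | intermediate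
14 | methyl 2-[bis(2,2,2-trifluoroethoxy)phosphoryl]-2-bromoacetate (racemic) | COC(=O)C(Br)P(=O)(OCC(F)(F)F)OCC(F)(F)F | intermediate
15 | (2S,6E,10E)-13-(furan-3-yl)-2,6,10-trimethyltrideca-6,10-dienal | O=C[C@@H](C)CCC/C(C)=C/CC/C(C)=C/CCc1ccoc1 | intermediate (product of the key step)
16 | methyl (2E,4S,8E,12E)-2-bromo-15-(furan-3-yl)-4,8,12-trimethylpentadeca-2,8,12-trienoate | COC(=O)/C(Br)=C\[C@@H](C)CCC/C(C)=C/CC/C(C)=C/CCc1ccoc1 | intermediate
17 | (2E,4S,8E,12E)-2-bromo-15-(furan-3-yl)-4,8,12-trimethylpentadeca-2,8,12-trien-1-ol | OC/C(Br)=C\[C@@H](C)CCC/C(C)=C/CC/C(C)=C/CCc1ccoc1 | intermediate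
18 | (2E,4S,8E,12E)-2-bromo-15-(furan-3-yl)-4,8,12-trimethylpentadeca-2,8,12-trienal | O=C/C(Br)=C\[C@@H](C)CCC/C(C)=C/CC/C(C)=C/CCc1ccoc1 | intermediate
19 | propanoic acid | CCC(=O)O | starting material
20 | dilithium prop-1-ene-1,1-bis(olate) | [Li+].[Li+].CC=C([O-])[O-] | intermediate (not isolated)
21 | (4E,6S,10E,14E)-4-bromo-17-(furan-3-yl)-3-hydroxy-2,6,10,14-tetramethylheptadeca-4,10,14-trienoic acid (C2/C3 diastereomers) | OC(=O)C(C)C(O)/C(Br)=C\[C@@H](C)CCC/C(C)=C/CC/C(C)=C/CCc1ccoc1 | intermediate
22 | (5E)-5-[(2S,6E,10E)-13-(furan-3-yl)-2,6,10-trimethyltrideca-6,10-dien-1-ylidene]-4-hydroxy-3-methyloxolan-2-one (C3/C4 diastereomers) | CC1C(O)/C(=C\[C@@H](C)CCC/C(C)=C/CC/C(C)=C/CCc2ccoc2)OC1=O | intermediate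
23 | (5E)-5-[(2S,6E,10E)-13-(furan-3-yl)-2,6,10-trimethyltrideca-6,10-dien-1-ylidene]-4-hydroxy-3-methylfuran-2(5H)-one | CC1=C(O)/C(=C\[C@@H](C)CCC/C(C)=C/CC/C(C)=C/CCc2ccoc2)OC1=O | intermediate
24 | hexadecanoyl chloride (palmitoyl chloride) | CCCCCCCCCCCCCCCC(=O)Cl | starting material
25 | (2E)-2-[(2S,6E,10E)-13-(furan-3-yl)-2,6,10-trimethyltrideca-6,10-dien-1-ylidene]-4-methyl-5-oxo-2,5-dihydrofuran-3-yl hexadecanoate | CCCCCCCCCCCCCCCC(=O)OC1=C(C)C(=O)O/C1=C/[C@@H](C)CCC/C(C)=C/CC/C(C)=C/CCc1ccoc1 | target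

Total step count: 18. Longest linear sequence: 15 steps (steps 1–4, 6–8 and 11–18); steps 5, 9 and 10 are side branches.

Steps most likely to fail

Step 11. The very lipophilic C18 enal may be converted only slowly in buffer, the available homologues may give insufficient enantioselectivity, and a long reaction time would let the product racemise at C7. The fallback sets out from 11 and comes back at 15. Enal 11 would be oxidised with Ag2O (from AgNO3 and aq. NaOH in EtOH) to (2E,6E,10E)-13-(furan-3-yl)-2,6,10-trimethyltrideca-2,6,10-trienoic acid F1. Carboxylate-directed Noyori-type hydrogenation with Ru(OAc)2[(S)-H8-BINAP] in MeOH under a few bar of H2, the ligand enantiomer being fixed beforehand on tiglic acid, should reduce only the conjugated alkene and give (2S,6E,10E)-13-(furan-3-yl)-2,6,10-trimethyltrideca-6,10-dienoic acid F2. LiAlH4 in Et2O would give (2S,6E,10E)-13-(furan-3-yl)-2,6,10-trimethyltrideca-6,10-dien-1-ol F3, and buffered Dess–Martin oxidation would return aldehyde 15.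

Step 16. Oxidative addition at the hindered trisubstituted vinyl bromide may be slow, so that base-induced loss of the C4 hydroxyl or erosion of the C5=C6 geometry competes with ring closure. The fallback sets out from 21 and comes back at 22, and makes the same C5–O1 bond by oxidative boron–copper coupling instead of halide–copper coupling. Miyaura borylation of 21 as its potassium salt (B2pin2, PdCl2(dppf), KOAc, 1,4-dioxane, 80 °C) should replace bromine by boron with retention and give (4Z,6S,10E,14E)-17-(furan-3-yl)-3-hydroxy-2,6,10,14-tetramethyl-4-(4,4,5,5-tetramethyl-1,3,2-dioxaborolan-2-yl)heptadeca-4,10,14-trienoic acid F4; the descriptor changes only because boron ranks below carbon. Chan–Lam-type coupling of the alkenylboronate with the internal carboxylic acid (Cu(OAc)2, pyridine, 4 Å sieves, air, CH2Cl2, rt) should then close ring A with retention to lactone 22.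

Step 12. With an α-branched aliphatic aldehyde the olefination may give an incomplete (E)/(Z) ratio, and any excess base could epimerise C7 of 15. The fallback sets out from 15 and comes back at 22, and takes the geometry from a syn hydrometalation instead of an olefination.
- Corey–Fuchs dibromo-olefination (CBr4, PPh3, Et3N, CH2Cl2, 0 °C) would give 3-[(3E,7E,12S)-14,14-dibromo-4,8,12-trimethyltetradeca-3,7,13-trien-1-yl]furan F5.
- n-BuLi (2.1 equiv, THF, −78 °C) followed by ClCO2Me would give methyl (4S,8E,12E)-15-(furan-3-yl)-4,8,12-trimethylpentadeca-8,12-dien-2-ynoate F6.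
- Hydrostannation with Bu3SnH and Pd(PPh3)4 (syn addition, tin α to the ester) should give methyl (2E,4S,8E,12E)-15-(furan-3-yl)-4,8,12-trimethyl-2-(tributylstannyl)pentadeca-2,8,12-trienoate F7.
- Iododestannylation with I2 in CH2Cl2 at 0 °C proceeds with retention and would give methyl (2E,4S,8E,12E)-15-(furan-3-yl)-2-iodo-4,8,12-trimethylpentadeca-2,8,12-trienoate F8; iodine is chosen because it spares the furan.
- The conditions of steps 13 to 16 would then lead through (2E,4S,8E,12E)-15-(furan-3-yl)-2-iodo-4,8,12-trimethylpentadeca-2,8,12-trien-1-ol F9, (2E,4S,8E,12E)-15-(furan-3-yl)-2-iodo-4,8,12-trimethylpentadeca-2,8,12-trienal F10 and (4E,6S,10E,14E)-17-(furan-3-yl)-3-hydroxy-4-iodo-2,6,10,14-tetramethylheptadeca-4,10,14-trienoic acid F11 to lactone 22.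

Further compounds
F1 | step 11 | (2E,6E,10E)-13-(furan-3-yl)-2,6,10-trimethyltrideca-2,6,10-trienoic acid | OC(=O)/C(C)=C/CC/C(C)=C/CC/C(C)=C/CCc1ccoc1
F2 | step 11 | (2S,6E,10E)-13-(furan-3-yl)-2,6,10-trimethyltrideca-6,10-dienoic acid | OC(=O)[C@@H](C)CCC/C(C)=C/CC/C(C)=C/CCc1ccoc1
F3 | step 11 | (2S,6E,10E)-13-(furan-3-yl)-2,6,10-trimethyltrideca-6,10-dien-1-ol | OC[C@@H](C)CCC/C(C)=C/CC/C(C)=C/CCc1ccoc1
F4 | step 16 | (4Z,6S,10E,14E)-17-(furan-3-yl)-3-hydroxy-2,6,10,14-tetramethyl-4-(4,4,5,5-tetramethyl-1,3,2-dioxaborolan-2-yl)heptadeca-4,10,14-trienoic acid | OC(=O)C(C)C(O)/C(B1OC(C)(C)C(C)(C)O1)=C\[C@@H](C)CCC/C(C)=C/CC/C(C)=C/CCc1ccoc1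
F5 | step 12 | 3-[(3E,7E,12S)-14,14-dibromo-4,8,12-trimethyltetradeca-3,7,13-trien-1-yl]furan | BrC(Br)=C[C@@H](C)CCC/C(C)=C/CC/C(C)=C/CCc1ccoc1
F6 | step 12 | methyl (4S,8E,12E)-15-(furan-3-yl)-4,8,12-trimethylpentadeca-8,12-dien-2-ynoate | COC(=O)C#C[C@@H](C)CCC/C(C)=C/CC/C(C)=C/CCc1ccoc1
F7 | step 12 | methyl (2E,4S,8E,12E)-15-(furan-3-yl)-4,8,12-trimethyl-2-(tributylstannyl)pentadeca-2,8,12-trienoate | COC(=O)/C(=C\[C@@H](C)CCC/C(C)=C/CC/C(C)=C/CCc1ccoc1)[Sn](CCCC)(CCCC)CCCC
F8 | step 12 | methyl (2E,4S,8E,12E)-15-(furan-3-yl)-2-iodo-4,8,12-trimethylpentadeca-2,8,12-trienoate | COC(=O)/C(I)=C\[C@@H](C)CCC/C(C)=C/CC/C(C)=C/CCc1ccoc1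
F9 | step 12 | (2E,4S,8E,12E)-15-(furan-3-yl)-2-iodo-4,8,12-trimethylpentadeca-2,8,12-trien-1-ol | OC/C(I)=C\[C@@H](C)CCC/C(C)=C/CC/C(C)=C/CCc1ccoc1
F10 | step 12 | (2E,4S,8E,12E)-15-(furan-3-yl)-2-iodo-4,8,12-trimethylpentadeca-2,8,12-trienal | O=C/C(I)=C\[C@@H](C)CCC/C(C)=C/CC/C(C)=C/CCc1ccoc1
F11 | step 12 | (4E,6S,10E,14E)-17-(furan-3-yl)-3-hydroxy-4-iodo-2,6,10,14-tetramethylheptadeca-4,10,14-trienoic acid | OC(=O)C(C)C(O)/C(I)=C\[C@@H](C)CCC/C(C)=C/CC/C(C)=C/CCc1ccoc1
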